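## Structural features

The target is a trans-fused hydroazulene. A cycloheptanone (C2, C3, C4, C5, C6, C10, C11) shares the C5–C6 bond with a cyclopentane (C5, C6, C7, C8, C9), and a 4-substituted furan-2(5H)-one hangs from C11 through the chain C12–C13. The five stereocentres form two groups. C2 (secondary methyl) stands next to quaternary C11, whose methyl is trans to the C2 methyl. The angular pair C5 (tertiary hydroxyl) and C6 (hydrogen anti to that hydroxyl) is tied to the C8 carbinol as a trans-1,3-diol across gem-dimethyl C9. C5 is fully substituted and lies between quaternary C9 and C6, and the C10 ketone is wedged between C6 and quaternary C11, so every bond of the five-membered ring is made in a crowded place. The C5 hydroxyl is β to the C10 carbonyl and β to C8 at the ketone level, so retro-aldol opening and E1cB loss of the C5 oxygen are the main dangers under base; C6 is epimerisable, and the butenolide tolerates neither strong base nor hard nucleophiles and must come late. The real difficulty is to close the cyclopentane around C5 with the right fusion and to set C5 relative to the remote C2/C11 pair. The key step uses the 1,4-relationship of the C8 and C10 oxygens through C7 and C6: with C8 as a non-enolisable aldehyde and C6=C7 as the exocyclic methylidene of the ring ketone, the substrate is a 4-substituted 4-pentenal, and hydroacylation joins C7 to C8 while creating C6.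

## Logic of the disconnections

26 from 25: the C8–H bond is cut, returning the carbinol to a ketone. This removes one stereocentre and exposes the 1,4-diketone. The forward reduction must deliver hydride from the face of the C5 hydroxyl and must prefer C8 over C10.

25 from 24, and 24 from 21 and 22: first the O–Si bond at C5, then the bond from C13 to the butenolide carbon. The heterocycle is the most base-sensitive part, so it is attached last by an sp3–sp2 coupling. The forward coupling needs an organozinc that tolerates two ketones, which is why C5 stays silylated until after it.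

21 from 20 from 19: the C13–I bond and the benzyl C–O bond. The benzyl ether is orthogonal to the tertiary silyl ether, so only the primary position is opened. The forward steps must leave ketones, silyl ether and C6 untouched.

19 from 18: the C7–C8 bond, the strategic cut. It removes the five-membered ring and the C6 stereocentre and leaves a monocyclic aldehyde–enone. The forward step must form the acyl–carbon bond in a 5-endo sense and deliver hydrogen to the correct face of C6.

18 from 16, and 16 from 13 and 14: the C6=C7 double bond, then the C6–C7 single bond. The methylidene is the most reactive group of the route and is therefore made immediately before use. The forward enolisation must spare the aldehyde, so it is done with a silyl triflate and an amine, not a lithium amide.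

13 from 12 from 11: the C8=O bond is traced back to a C8=CH2 vinyl group, and the O–Si bond is removed. The vinyl group is a robust aldehyde surrogate. The cleavage must come before any other alkene exists.

11 from 9 and 10: the C5–C9 bond. One allyl-metal addition with allylic transposition joins both quaternary carbons and removes the C5 stereocentre. The forward step must choose the C5 carbonyl over C10 and the face of C5 anti to the C11 side chain.

9 from 8, and 8 from 6: the enol ether C–O bond, then the C2–CH3 and C11–CH3 bonds. Both methyl groups and the absolute configuration come from one catalytic asymmetric operation on an achiral dienone. The forward step needs ligand control at C2 and anti alkylation at C11.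

6 from 4, 4 from 2 and 3, 2 from 1: the C11=C2 unsaturation, the C11–C12 bond and the enol ether. These lead back to cycloheptane-1,3-dione, whose two carbonyls map onto C5 and C10. The forward steps need regioselective α′-chemistry, which the vinylogous ester provides.

## Other disconnections considered

Alternative 1: The cut is C2–C3 with C5–C10 re-formed, taking the seven-membered ring back to the bicyclo[3.1.0]hexane A1, a cis-1-alkenyl-2-vinyl siloxycyclopropane built on a cyclopentane that already carries C8 and C9. Forward, warming A1 should trigger the [3,3] shift through a boat transition state and give the cycloheptadiene A2, with C10=C11 as a silyl enol ether and C4=C5 as a ring-fusion alkene.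
- In its favour: the ring-forming event is concerted, needs no catalyst and is driven by strain release. The E-geometry of the alkenyl group is translated stereospecifically into C2. The enol ether of A2 is regiodefined for C11 methylation. The C8 oxygen arrives with the cyclopentane building block, so no late ketone differentiation is needed.
- Against it here: after A2 the C5 tertiary alcohol must still be introduced by face-selective Markovnikov hydration of C4=C5 (for example a Mukaiyama hydration), and that step would also decide the ring fusion. C11 must still be quaternised. A1 is a fully substituted, stereodefined siloxycyclopropane that is itself demanding to make.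
- Comparison: Alternative 1 is the better plan on predictability of the ring closure, on convergency and on C8. The chosen plan is better on the C5 carbinol and the fusion, which it settles before and during the key step. Step economy is judged roughly equal, because the hydration and redox adjustments after A2 use up what the convergent assembly saves.

Alternative 2: The cut removes the two methyl groups (C2–CH3 and C11–CH3) from the ketal-protected 2-allyl enone A3. Forward, Me3Al adds to C2 under Cu(OTf)2 and a chiral phosphoramidite, and the C11 enolate is quenched with MeI to give A4.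
- In its favour: one early catalytic step sets the absolute configuration and the trans-dimethyl array. A3 is an ordinary enone, more electrophilic than the vinylogous-ester dienone 6 on which the chosen route does the same operation, so on this single step Alternative 2 is the better.
- Against it here: it does nothing for the cyclopentane, C5, C6 or C8. The allyl group is one carbon too long and needs oxidative trimming. Making A3 from the 1,3-dione requires substitution and unsaturation on the side away from the ketal, where kinetic enolisation of a β-keto ketal is not naturally directed. The ketal must later be removed to reach the stage that 9 reaches directly.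
- Comparison: mechanistically the two are equal, since step 4 of the chosen route is the same reaction type. Alternative 2 is a different placing of the strategic weight more than a rival for the ring closure. In step economy the ketal handling and allyl trimming would cost several operations more than direct introduction of the benzyloxyethyl chain.

Alternative 3: The cut is C6–C7. Forward, the methyl ketone A5 is deprotonated twice (C6 of the ring ketone, C7 of the methyl ketone) and the bis-enolate is oxidised with Fe(acac)3 to the diketone A6.
- In its favour: A6 is the same 1,4-diketone as 19 apart from the protecting group, so the endgame is identical. No aldehyde, no reactive methylidene ketone and no precious metal are needed, and decarbonylation cannot occur. The precursor is two steps from 13, as is 18, so step economy is equal; on reagent cost and on avoiding the sensitive enone, Alternative 3 is the better.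
- Against it here: the C6 lithium enolate carries the C5 silyloxy group in its β-position and must be warmed for oxidation, which invites E1cB loss. Intramolecular coupling must beat intermolecular homo-coupling. Carbon (C7) is delivered to C6 from the side of the tether, which is expected to favour the cis fusion and to require a later C6 epimerisation next to a β-leaving group.
- Comparison: in the hydroacylation it is hydrogen, not carbon, that arrives at C6 from the tether side, which is the reason the chosen plan is preferred on the ring fusion. Both plans need the same congested bis-carbonyl precursor family and the same number of steps.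

Key step: step 11

Remarks on the chemistry:
- Locants C2–C13 of the target are kept for all intermediates.
- The configurations of 18 and 19 were re-derived from the target and keep its spatial arrangement; C5 reads R in 18 only because the methylidene raises C6 above C9 in priority.
- Base equilibration of C6 after ring closure is not relied on, since a C6 enolate has the C5 oxygen as a β-leaving group.
- Benzyl 2-iodoethyl ether is treated as a purchasable reagent.
- The sense of induction in step 4 is assumed from 2-substituted cycloalkenones and the ligand antipode is chosen accordingly.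
- Relative to a bis-silyl design, the side chain is carried as a benzyl ether so that the primary position can be opened while C5 stays protected, and the rhodium cation is used as its BF4 salt instead of a perchlorate.

## Route

Step 1
Reactants: 1 cycloheptane-1,3-dione
Product: 2 3-(2-methylpropoxy)cyclohept-2-en-1-one
Conditions: 2-methylpropan-1-ol, PPTS (cat.), toluene, reflux, Dean–Stark
Reagents that add atoms: 2-methylpropan-1-ol, CC(C)CO
Why: Acid-catalysed condensation with azeotropic removal of water gives the vinylogous ester, which differentiates the two carbonyls (future C10 and C5) and leaves only the α′ carbon (future C11) for kinetic deprotonation.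

Step 2
Reactants: 2 3-(2-methylpropoxy)cyclohept-2-en-1-one; 3 benzyl 2-iodoethyl ether
Product: 4 rac-7-[2-(benzyloxy)ethyl]-3-(2-methylpropoxy)cyclohept-2-en-1-one
Conditions: LiN(iPr)2, THF, −78 °C; then 3, DMPU, −78 °C → rt
Reagents that add atoms: none
Why: Stork–Danheiser alkylation: a 3-alkoxyenone is deprotonated kinetically at the α′ carbon and the lithium enolate is C-alkylated by the primary iodide, with DMPU offsetting the deactivating β-oxygen; the new centre is racemic and is erased in step 3.

Step 3
Reactants: 4 rac-7-[2-(benzyloxy)ethyl]-3-(2-methylpropoxy)cyclohept-2-en-1-one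
Product: 6 2-[2-(benzyloxy)ethyl]-6-(2-methylpropoxy)cyclohepta-2,6-dien-1-one, via trimethylsilyl dienol ether 5 (not isolated)
Conditions: LiN(iPr)2, Me3SiCl, THF, −78 °C; then Pd(OAc)2 (10 mol%), O2 (1 atm), DMSO, rt
Reagents that add atoms: none
Why: Saegusa–Ito oxidation: C11 is the only enolisable position, so a single dienol ether forms, and the palladium enolate should lose a β-hydrogen from ring carbon C2 to give the endocyclic cross-conjugated dienone; divalent palladium is regenerated by O2.

Step 4
Reactants: 6 2-[2-(benzyloxy)ethyl]-6-(2-methylpropoxy)cyclohepta-2,6-dien-1-one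
Product: 8 (6R,7R)-7-[2-(benzyloxy)ethyl]-6,7-dimethyl-3-(2-methylpropoxy)cyclohept-2-en-1-one, via dimethylaluminium enolate 7 (not isolated)
Conditions: Me3Al, Cu(OTf)2 (5 mol%), BINOL-derived phosphoramidite of bis(1-phenylethyl)amine (10 mol%, antipode giving 2R), Et2O, −30 °C; then MeLi, MeI, DMPU, THF, −30 → 0 °C
Reagents that add atoms: trimethylaluminium, C[Al](C)C; iodomethane, CI
Why: Copper-catalysed asymmetric conjugate addition with enolate alkylation: methyl adds to C2, the β-carbon of the more electrophilic enone half (the alkoxy-bearing β′-carbon is deactivated), on the face chosen by the ligand, which fixes the absolute configuration of the route. The aluminium enolate, activated as its lithium aluminate, should be methylated at C11 anti to the new pseudoaxial C2 methyl, giving the trans-dimethyl array with the side chain cis to the C2 methyl.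

Step 5
Reactants: 8 (6R,7R)-7-[2-(benzyloxy)ethyl]-6,7-dimethyl-3-(2-methylpropoxy)cyclohept-2-en-1-one
Product: 9 (4R,5R)-4-[2-(benzyloxy)ethyl]-4,5-dimethylcycloheptane-1,3-dione
Conditions: 1 M aq. HCl, THF, rt
Reagents that add atoms: water, O
Why: Enol ether hydrolysis (protonation at C6, water addition at C5, loss of the alcohol); neither stereocentre can enolise (C11 quaternary, C2 β to the carbonyl) and the benzyl ether is stable to dilute acid.

Step 6
Reactants: 9 (4R,5R)-4-[2-(benzyloxy)ethyl]-4,5-dimethylcycloheptane-1,3-dione; 10 1-bromo-3-methylbut-2-ene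
Product: 11 (2R,3R,6S)-2-[2-(benzyloxy)ethyl]-6-hydroxy-2,3-dimethyl-6-(2-methylbut-3-en-2-yl)cycloheptan-1-one
Conditions: In powder, THF/H2O (1:1), rt
Reagents that add atoms: none
Why: Barbier allylation: the allylindium species formed in water adds through its γ-carbon, so the CMe2 terminus bonds to C5 and both quaternary carbons are joined at once, and the aqueous medium tolerates the acidic 1,3-dione. C5 should react in preference to neopentylic C10, and attack is expected anti to the pseudoaxial C11 side chain and the C2 methyl, which places the hydroxyl cis to the side chain as required.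

Step 7
Reactants: 11 (2R,3R,6S)-2-[2-(benzyloxy)ethyl]-6-hydroxy-2,3-dimethyl-6-(2-methylbut-3-en-2-yl)cycloheptan-1-one
Product: 12 (2R,3R,6S)-2-[2-(benzyloxy)ethyl]-2,3-dimethyl-6-(2-methylbut-3-en-2-yl)-6-[(triethylsilyl)oxy]cycloheptan-1-one
Conditions: Et3SiOTf, 2,6-lutidine, CH2Cl2, −78 → 0 °C
Reagents that add atoms: triethylsilyl trifluoromethanesulfonate, CC[Si](CC)(CC)OS(=O)(=O)C(F)(F)F
Why: Silylation of the hindered tertiary alcohol with the silyl triflate; the ether blocks retro-aldol and retro-allylation and is stable to ozone, soft enolisation and the cationic rhodium catalyst.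

Step 8
Reactants: 12 (2R,3R,6S)-2-[2-(benzyloxy)ethyl]-2,3-dimethyl-6-(2-methylbut-3-en-2-yl)-6-[(triethylsilyl)oxy]cycloheptan-1-one
Product: 13 2-[(1S,4R,5R)-4-[2-(benzyloxy)ethyl]-4,5-dimethyl-3-oxo-1-[(triethylsilyl)oxy]cycloheptyl]-2-methylpropanal
Conditions: O3, CH2Cl2, −78 °C (stopped at first excess); then PPh3, −78 °C → rt
Reagents that add atoms: ozone, [O-][O+]=O
Why: Ozonolysis with reductive work-up cleaves the only alkene to the C8 aldehyde; it precedes formation of C6=C7 because ozone would not distinguish reliably between the vinyl group and an enone methylidene, and PPh3 reduces the ozonide cold so that no peroxide is concentrated.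

Step 9
Reactants: 13 2-[(1S,4R,5R)-4-[2-(benzyloxy)ethyl]-4,5-dimethyl-3-oxo-1-[(triethylsilyl)oxy]cycloheptyl]-2-methylpropanal; 14 Eschenmoser's salt (N,N-dimethylmethylideneammonium iodide)
Product: 16 2-[(1S,4R,5R)-4-[2-(benzyloxy)ethyl]-2-[(dimethylamino)methyl]-4,5-dimethyl-3-oxo-1-[(triethylsilyl)oxy]cycloheptyl]-2-methylpropanal (both C6 epimers), via trimethylsilyl enol ether 15 (not isolated)
Conditions: Me3SiOTf, Et3N, CH2Cl2, 0 °C; then 14, CH2Cl2, rt; aq. NaHCO3 work-up
Reagents that add atoms: none
Why: Soft enolisation and Mannich reaction: the C10 ketone can enolise only toward C6, the non-enolisable aldehyde is untouched by the silyl triflate and amine (a lithium amide would attack it), and the silyl enol ether is aminomethylated at C6; the C6 epimers are inconsequential.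

Step 10
Reactants: 16 2-[(1S,4R,5R)-4-[2-(benzyloxy)ethyl]-2-[(dimethylamino)methyl]-4,5-dimethyl-3-oxo-1-[(triethylsilyl)oxy]cycloheptyl]-2-methylpropanal
Product: 18 2-[(1R,4R,5R)-4-[2-(benzyloxy)ethyl]-4,5-dimethyl-2-methylidene-3-oxo-1-[(triethylsilyl)oxy]cycloheptyl]-2-methylpropanal, via trimethylammonium iodide 17 (not isolated)
Conditions: MeI, CH2Cl2, rt; then aq. NaHCO3/CH2Cl2, rt
Reagents that add atoms: none
Why: Exhaustive methylation and E1cB elimination: the ammonium group is a far better leaving group than the C5 silyloxy group, so bicarbonate should unveil C6=C7 without loss of the C5 oxygen; the methylidene is flanked by two fully substituted carbons, which slows dimerisation, and it is used at once.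

Step 11
Reactants: 18 2-[(1R,4R,5R)-4-[2-(benzyloxy)ethyl]-4,5-dimethyl-2-methylidene-3-oxo-1-[(triethylsilyl)oxy]cycloheptyl]-2-methylpropanal
Product: 19 (3aS,5R,6R,8aS)-5-[2-(benzyloxy)ethyl]-1,1,5,6-tetramethyl-8a-[(triethylsilyl)oxy]hexahydroazulene-2,4(1H,3H)-dione (trans-fused)
Conditions: [Rh(nbd)(dppe)]BF4 (10 mol%, pre-hydrogenated to [Rh(dppe)(acetone)2]BF4, H2 removed), degassed acetone, 25 → 50 °C
Reagents that add atoms: none
Why: Oxidative addition of the C8–H bond to the monovalent rhodium cation gives an acyl rhodium hydride that holds the C6=C7 methylidene by chelation; hydride migrates to C6 and rhodium to C7, and the six-membered acyl–alkyl rhodacycle of trivalent rhodium closes C7–C8 by reductive elimination. The closest known reaction type is the rhodium–diphosphine cyclisation of 4-substituted 4-pentenals to 3-substituted cyclopentanones, with the C10 acyl group as the 4-substituent here. The cyclopentanone closes in a formally 5-endo-trig sense (both alkene carbons end in the ring), which is feasible because the C–C bond is made from a six-membered metallacycle and not by direct attack of an acyl nucleophile. C6 is the only new stereocentre: rhodium is tethered through C8–C9 to the alkene face on which the pseudoaxial C9 arm stands, so hydride should arrive at C6 cis to C9 and anti to the silyloxy group, which is the trans fusion. The step needs hydroacylation to outrun decarbonylation and isomerisation: the methylidene has no allylic hydrogen (C5 quaternary, C10 carbonyl), the aldehyde cannot enolise, and gem-dimethyl C9 with fully substituted C5 press the reacting ends together. Hydride transfer to C7 instead would give a five-membered rhodium enolate that cannot close a cyclobutanone and should revert. The BF4 salt avoids a perchlorate, and acetone keeps the cation solvated against binding by the benzyl arene.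

Step 12
Reactants: 19 (3aS,5R,6R,8aS)-5-[2-(benzyloxy)ethyl]-1,1,5,6-tetramethyl-8a-[(triethylsilyl)oxy]hexahydroazulene-2,4(1H,3H)-dione
Product: 20 (3aS,5R,6R,8aS)-5-(2-hydroxyethyl)-1,1,5,6-tetramethyl-8a-[(triethylsilyl)oxy]hexahydroazulene-2,4(1H,3H)-dione
Conditions: H2 (1 atm), 10% Pd/C, EtOAc, rt
Reagents that add atoms: none
Why: Hydrogenolysis of the benzyl ether in a non-protic solvent leaves the tertiary silyl ether, both ketones and C6 untouched, so only the primary position is opened.

Step 13
Reactants: 20 (3aS,5R,6R,8aS)-5-(2-hydroxyethyl)-1,1,5,6-tetramethyl-8a-[(triethylsilyl)oxy]hexahydroazulene-2,4(1H,3H)-dione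
Product: 21 (3aS,5R,6R,8aS)-5-(2-iodoethyl)-1,1,5,6-tetramethyl-8a-[(triethylsilyl)oxy]hexahydroazulene-2,4(1H,3H)-dione
Conditions: I2, PPh3, imidazole, CH2Cl2, 0 °C → rt
Reagents that add atoms: iodine, [I][I]
Why: Appel-type iodination of the primary alcohol; the open form of any C10 lactol is drained as the alkoxyphosphonium salt, and no other hydroxyl is free.

Step 14
Reactants: 21 (3aS,5R,6R,8aS)-5-(2-iodoethyl)-1,1,5,6-tetramethyl-8a-[(triethylsilyl)oxy]hexahydroazulene-2,4(1H,3H)-dione; 22 4-bromofuran-2(5H)-one
Product: 24 (3aS,5R,6R,8aS)-1,1,5,6-tetramethyl-5-[2-(5-oxo-2,5-dihydrofuran-3-yl)ethyl]-8a-[(triethylsilyl)oxy]hexahydroazulene-2,4(1H,3H)-dione, via alkylzinc iodide 23 (not isolated)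
Conditions: Zn dust (activated with Me3SiCl/BrCH2CH2Br), LiCl, THF, 30 °C; then 22, Pd(OAc)2 (3 mol%), SPhos (6 mol%), THF, rt
Reagents that add atoms: none
Why: Negishi coupling: zinc inserts into the primary C–I bond to give an alkylzinc iodide that tolerates both ketones and meets no free hydroxyl, and palladium with a bulky biarylphosphine should couple it to the activated vinyl bromide faster than β-hydride elimination.

Step 15
Reactants: 24 (3aS,5R,6R,8aS)-1,1,5,6-tetramethyl-5-[2-(5-oxo-2,5-dihydrofuran-3-yl)ethyl]-8a-[(triethylsilyl)oxy]hexahydroazulene-2,4(1H,3H)-dione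
Product: 25 (3aS,5R,6R,8aS)-8a-hydroxy-1,1,5,6-tetramethyl-5-[2-(5-oxo-2,5-dihydrofuran-3-yl)ethyl]hexahydroazulene-2,4(1H,3H)-dione
Conditions: HF·pyridine, pyridine, THF, 0 °C → rt
Reagents that add atoms: none
Why: Buffered acidic fluoride cleaves the tertiary silyl ether without generating a free alkoxide, which avoids retro-aldol opening of the β-hydroxy diketone; the butenolide is stable to these conditions.

Step 16
Reactants: 25 (3aS,5R,6R,8aS)-8a-hydroxy-1,1,5,6-tetramethyl-5-[2-(5-oxo-2,5-dihydrofuran-3-yl)ethyl]hexahydroazulene-2,4(1H,3H)-dione
Product: 26 (2S,3aS,5R,6R,8aS)-2,8a-dihydroxy-1,1,5,6-tetramethyl-5-[2-(5-oxo-2,5-dihydrofuran-3-yl)ethyl]octahydroazulen-4(1H)-one (CNP0077405.3)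
Conditions: Me4NBH(OAc)3, MeCN/AcOH (1:1), −30 → 0 °C
Reagents that add atoms: none
Why: Evans–Saksena reduction: the C5 hydroxyl exchanges onto boron and the alkoxy(diacetoxy)borohydride delivers hydride internally to the C8 carbonyl through a six-membered transition state over C9, so the new hydroxyl is anti to the C5 hydroxyl (trans-1,3-diol). The cyclopentanone C8 is expected to react ahead of C10, a cycloheptanone shielded by quaternary C11 and C6, and the reagent does not reduce the butenolide.

## Compound list

1 | cycloheptane-1,3-dione | O=C1CCCCC(=O)C1 | starting material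
2 | 3-(2-methylpropoxy)cyclohept-2-en-1-one | CC(C)COC1=CC(=O)CCCC1 | intermediate
3 | benzyl 2-iodoethyl ether | ICCOCc1ccccc1 | starting material
4 | rac-7-[2-(benzyloxy)ethyl]-3-(2-methylpropoxy)cyclohept-2-en-1-one (racemic) | CC(C)COC1=CC(=O)C(CCOCc2ccccc2)CCC1 | intermediate
5 | trimethylsilyl dienol ether of 4 (1-[2-(benzyloxy)ethyl]-4-(2-methylpropoxy)-2-(trimethylsilyloxy)cyclohepta-1,3-diene) | CC(C)COC1=CC(O[Si](C)(C)C)=C(CCOCc2ccccc2)CCC1 | intermediate (not isolated)
6 | 2-[2-(benzyloxy)ethyl]-6-(2-methylpropoxy)cyclohepta-2,6-dien-1-one | CC(C)COC1=CC(=O)C(CCOCc2ccccc2)=CCC1 | intermediate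
7 | dimethylaluminium enolate of the conjugate adduct (C2 R, C10=C11 enolate) | C[C@@H]1CCC(OCC(C)C)=CC(O[Al](C)C)=C1CCOCc1ccccc1 | intermediate (not isolated)
8 | (6R,7R)-7-[2-(benzyloxy)ethyl]-6,7-dimethyl-3-(2-methylpropoxy)cyclohept-2-en-1-one | C[C@@H]1CCC(OCC(C)C)=CC(=O)[C@]1(C)CCOCc1ccccc1 | intermediate
9 | (4R,5R)-4-[2-(benzyloxy)ethyl]-4,5-dimethylcycloheptane-1,3-dione | C[C@@H]1CCC(=O)CC(=O)[C@]1(C)CCOCc1ccccc1 | intermediate
10 | 1-bromo-3-methylbut-2-ene | CC(C)=CCBr | starting material
11 | (2R,3R,6S)-2-[2-(benzyloxy)ethyl]-6-hydroxy-2,3-dimethyl-6-(2-methylbut-3-en-2-yl)cycloheptan-1-one | C[C@@H]1CC[C@](C(C)(C)C=C)(O)CC(=O)[C@]1(C)CCOCc1ccccc1 | intermediate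
12 | (2R,3R,6S)-2-[2-(benzyloxy)ethyl]-2,3-dimethyl-6-(2-methylbut-3-en-2-yl)-6-[(triethylsilyl)oxy]cycloheptan-1-one | C[C@@H]1CC[C@](C(C)(C)C=C)(O[Si](CC)(CC)CC)CC(=O)[C@]1(C)CCOCc1ccccc1 | intermediate
13 | 2-[(1S,4R,5R)-4-[2-(benzyloxy)ethyl]-4,5-dimethyl-3-oxo-1-[(triethylsilyl)oxy]cycloheptyl]-2-methylpropanal | C[C@@H]1CC[C@](C(C)(C)C=O)(O[Si](CC)(CC)CC)CC(=O)[C@]1(C)CCOCc1ccccc1 | intermediate
14 | Eschenmoser's salt (N,N-dimethylmethylideneammonium iodide) | C=[N+](C)C.[I-] | starting material
15 | trimethylsilyl enol ether of 13 (C6=C10) | C[C@@H]1CC[C@](C(C)(C)C=O)(O[Si](CC)(CC)CC)C=C(O[Si](C)(C)C)[C@]1(C)CCOCc1ccccc1 | intermediate (not isolated)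
16 | 2-[(1S,4R,5R)-4-[2-(benzyloxy)ethyl]-2-[(dimethylamino)methyl]-4,5-dimethyl-3-oxo-1-[(triethylsilyl)oxy]cycloheptyl]-2-methylpropanal (C6 epimers) | C[C@@H]1CC[C@](C(C)(C)C=O)(O[Si](CC)(CC)CC)C(CN(C)C)C(=O)[C@]1(C)CCOCc1ccccc1 | intermediate
17 | trimethylammonium iodide of 16 | C[C@@H]1CC[C@](C(C)(C)C=O)(O[Si](CC)(CC)CC)C(C[N+](C)(C)C)C(=O)[C@]1(C)CCOCc1ccccc1.[I-] | intermediate (not isolated)
18 | 2-[(1R,4R,5R)-4-[2-(benzyloxy)ethyl]-4,5-dimethyl-2-methylidene-3-oxo-1-[(triethylsilyl)oxy]cycloheptyl]-2-methylpropanal | C[C@@H]1CC[C@](C(C)(C)C=O)(O[Si](CC)(CC)CC)C(=C)C(=O)[C@]1(C)CCOCc1ccccc1 | intermediate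
19 | (3aS,5R,6R,8aS)-5-[2-(benzyloxy)ethyl]-1,1,5,6-tetramethyl-8a-[(triethylsilyl)oxy]hexahydroazulene-2,4(1H,3H)-dione | C[C@@H]1CC[C@]2(O[Si](CC)(CC)CC)[C@H](CC(=O)C2(C)C)C(=O)[C@]1(C)CCOCc1ccccc1 | intermediate
20 | (3aS,5R,6R,8aS)-5-(2-hydroxyethyl)-1,1,5,6-tetramethyl-8a-[(triethylsilyl)oxy]hexahydroazulene-2,4(1H,3H)-dione | C[C@@H]1CC[C@]2(O[Si](CC)(CC)CC)[C@H](CC(=O)C2(C)C)C(=O)[C@]1(C)CCO | intermediate
21 | (3aS,5R,6R,8aS)-5-(2-iodoethyl)-1,1,5,6-tetramethyl-8a-[(triethylsilyl)oxy]hexahydroazulene-2,4(1H,3H)-dione | C[C@@H]1CC[C@]2(O[Si](CC)(CC)CC)[C@H](CC(=O)C2(C)C)C(=O)[C@]1(C)CCI | intermediate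
22 | 4-bromofuran-2(5H)-one | O=C1OCC(Br)=C1 | starting material
23 | alkylzinc iodide from 21 | C[C@@H]1CC[C@]2(O[Si](CC)(CC)CC)[C@H](CC(=O)C2(C)C)C(=O)[C@]1(C)CC[Zn]I | intermediate (not isolated)
24 | (3aS,5R,6R,8aS)-1,1,5,6-tetramethyl-5-[2-(5-oxo-2,5-dihydrofuran-3-yl)ethyl]-8a-[(triethylsilyl)oxy]hexahydroazulene-2,4(1H,3H)-dione | C[C@@H]1CC[C@]2(O[Si](CC)(CC)CC)[C@H](CC(=O)C2(C)C)C(=O)[C@]1(C)CCC1=CC(=O)OC1 | intermediate
25 | (3aS,5R,6R,8aS)-8a-hydroxy-1,1,5,6-tetramethyl-5-[2-(5-oxo-2,5-dihydrofuran-3-yl)ethyl]hexahydroazulene-2,4(1H,3H)-dione | C[C@@H]1CC[C@]2(O)[C@H](CC(=O)C2(C)C)C(=O)[C@]1(C)CCC1=CC(=O)OC1 | intermediate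
26 | (2S,3aS,5R,6R,8aS)-2,8a-dihydroxy-1,1,5,6-tetramethyl-5-[2-(5-oxo-2,5-dihydrofuran-3-yl)ethyl]octahydroazulen-4(1H)-one | C[C@@H]1CC[C@]2(O)[C@H](C[C@H](O)C2(C)C)C(=O)[C@]1(C)CCC1=CC(=O)OC1 | target

## Step count and least certain steps

Total step count: 16. Longest linear sequence: 16 steps from 1; the route is fully linear, and 3, 10, 14 and 22 are bought.

Step 11 (key step). The most likely failure is decarbonylation of the crowded acyl rhodium hydride outpacing insertion into a hindered, electron-poor 1,1-disubstituted alkene, which also ties the catalyst up as a carbonyl complex. Misdirected hydride transfer to C7 would add to the loss. Fallback, from 13 to 19: MeMgBr (THF, −78 °C) adds to the aldehyde of 13, in preference to the shielded C10 ketone, to give the secondary carbinol F1. Dess–Martin oxidation gives the methyl ketone F2. Double deprotonation with LiN(iPr)2 at C6 and at the C7 methyl, then oxidation of the bis-enolate with Fe(acac)3 at high dilution, forms C6–C7 and gives 19. In that case the fusion may have to be checked and corrected at C6.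

Step 6. The most likely failure is poor facial selectivity at C5, because control comes from centres across a flexible seven-membered ring; partial bonding through the unbranched allyl terminus is a second risk. Fallback, from 11 back to 11: the order in which the two C5 substituents arrive is reversed. The unwanted epimer (or mixture) of 11 is dehydrated with SOCl2/pyridine to the conjugated enone F3. Nucleophilic epoxidation with H2O2/NaOH then places oxygen on C5 from the face the carbon nucleophile had preferred, giving the epoxy ketone F4. SmI2 (THF/MeOH, −90 °C) cleaves the C6–O bond and returns the desired C5 epimer of 11.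

Step 4. The most likely failures are slow turnover because the vinylogous ester lowers the electrophilicity of the dienone, and sluggish C-methylation of the aluminium enolate with erosion of the trans selectivity. Fallback, from 6 to 8: the three-component coupling is split. Me2Zn with Cu(OTf)2 and the same phosphoramidite adds methyl to C2, and the zinc enolate is trapped with Me3SiOTf as the isolable silyl dienol ether F5. MeLi then releases a lithium enolate, which is methylated with MeI/DMPU to 8.

Step 3. The most likely failure is β-hydride loss toward the side chain, giving an exocyclic alkylidene ketone instead of the ring enone. Fallback, from 4 to 6: the silyl dienol ether 5 is brominated with NBS to the tertiary α-bromo ketone F6. Dehydrobromination with Li2CO3/LiBr in DMF at 120 °C, an ionic elimination under equilibrating conditions, should give 6 as the more stable endocyclic isomer.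

Step 16. The most likely failure is competing reduction of the C10 ketone, which is also β to the C5 hydroxyl, or incomplete facial control at C8. Fallback, from 25 to 26: the C5 hydroxyl is converted with ClSiH(iPr)2/imidazole into the diisopropylsilyl ether F7. On activation of the more accessible C8 carbonyl with SnCl4 at −78 °C, its Si–H bond transfers hydride internally from the same face through a covalent tether. HF·pyridine then removes silicon and gives 26.

## Further compounds

F1 | step 11 | (2R,3R,6S)-2-[2-(benzyloxy)ethyl]-6-(3-hydroxy-2-methylbutan-2-yl)-2,3-dimethyl-6-[(triethylsilyl)oxy]cycloheptan-1-one (C8 epimers) | C[C@@H]1CC[C@](C(C)(C)C(C)O)(O[Si](CC)(CC)CC)CC(=O)[C@]1(C)CCOCc1ccccc1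
F2 | step 11 | (2R,3R,6S)-2-[2-(benzyloxy)ethyl]-2,3-dimethyl-6-(2-methyl-3-oxobutan-2-yl)-6-[(triethylsilyl)oxy]cycloheptan-1-one | C[C@@H]1CC[C@](C(C)(C)C(C)=O)(O[Si](CC)(CC)CC)CC(=O)[C@]1(C)CCOCc1ccccc1
F3 | step 6 | (6R,7R)-7-[2-(benzyloxy)ethyl]-6,7-dimethyl-3-(2-methylbut-3-en-2-yl)cyclohept-2-en-1-one | C[C@@H]1CCC(C(C)(C)C=C)=CC(=O)[C@]1(C)CCOCc1ccccc1
F4 | step 6 | C5,C6-epoxide of F3 with the oxygen on the face of the C11 side chain | C[C@@H]1CC[C@]2(C(C)(C)C=C)O[C@@H]2C(=O)[C@]1(C)CCOCc1ccccc1
F5 | step 4 | trimethylsilyl dienol ether of the C2 (R) conjugate adduct (C10=C11) | C[C@@H]1CCC(OCC(C)C)=CC(O[Si](C)(C)C)=C1CCOCc1ccccc1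
F6 | step 3 | rac-7-[2-(benzyloxy)ethyl]-7-bromo-3-(2-methylpropoxy)cyclohept-2-en-1-one | CC(C)COC1=CC(=O)C(Br)(CCOCc2ccccc2)CCC1
F7 | step 16 | C5 diisopropylsilyl (Si–H) ether of 25 | C[C@@H]1CC[C@]2(O[SiH](C(C)C)C(C)C)[C@H](CC(=O)C2(C)C)C(=O)[C@]1(C)CCC1=CC(=O)OC1
A1 | alternative 1 | cis-6-[(E)-alkenyl]-1-vinyl-6-(trimethylsilyloxy)bicyclo[3.1.0]hexane carrying the C8 silyl ether and C9 gem-dimethyl group | C=C[C@]12[C@H](C[C@H](O[Si](C)(C)C(C)(C)C)C1(C)C)[C@@]2(O[Si](C)(C)C)/C(CCO[Si](C)(C)C(C)(C)C)=C/C
A2 | alternative 1 | hydroazulene dienyl silyl enol ether (C4=C5, C10=C11) | C[C@@H]1CC=C2[C@H](C[C@H](O[Si](C)(C)C(C)(C)C)C2(C)C)C(O[Si](C)(C)C)=C1CCO[Si](C)(C)C(C)(C)C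
A3 | alternative 2 | 2-allyl-6,6-(ethylenedioxy)cyclohept-2-en-1-one | C=CCC1=CCCC2(OCCO2)CC1=O
A4 | alternative 2 | trans-dimethyl 2-allyl cycloheptanone ketal | C[C@@H]1CCC2(OCCO2)CC(=O)[C@]1(C)CC=C
A5 | alternative 3 | monocyclic C8 methyl ketone / C10 ring ketone with C5 triethylsilyl ether and side-chain tert-butyldimethylsilyl ether | C[C@@H]1CC[C@](C(C)(C)C(C)=O)(O[Si](CC)(CC)CC)CC(=O)[C@]1(C)CCO[Si](C)(C)C(C)(C)C
A6 | alternative 3 | bicyclic 1,4-diketone with side-chain tert-butyldimethylsilyl ether | C[C@@H]1CC[C@]2(O[Si](CC)(CC)CC)[C@H](CC(=O)C2(C)C)C(=O)[C@]1(C)CCO[Si](C)(C)C(C)(C)C
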